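Numbering used below: ring A (the benzoate ring) carries the lactone carbonyl on position 1, OH on position 2, prenyl on position 3, the pyran oxygen on position 4, the pyran CH on position 5 and the diaryl ether oxygen on position 6; ring B carries the ether oxygen on position 1, H on position 2, OH on position 3, the pyran oxygen on position 4, the pyran CH on position 5 and the ester oxygen on position 6.
Cuts, last bond first: the O–Si bond on position 2 of ring A; the lactone bond from the ester oxygen to position 6 of ring B (oxidative C–H acyloxylation: this carbon is para to the free hydroxyl on position 3 of ring B, so two-electron oxidation of that phenol makes it electrophilic toward the carboxylate on position 1 of ring A, which the diaryl ether oxygen holds next to it); both pyran rings and the prenyl C–C bond on position 3 of ring A (three oxygen-to-carbon sigmatropic shifts); the C–O bond on position 4 of ring B (Baeyer–Villiger); the diaryl ether bond from oxygen to position 1 of ring B (SNAr).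
Forward: the diaryl ether is made first from a symmetric 2,6-dihydroxybenzoate and a 4-fluorobenzaldehyde, the aldehyde becomes the phenol on position 4 of ring B, one thermal operation then installs the prenyl group and closes the ring A and ring B pyrans, and the seven-membered lactone is closed last.
Stereochemistry: the target has no stereocentre and no stereogenic double bond, so nothing has to be set.

Key step: step 13

Remark: 3-chloro-3-methylbut-1-yne is taken as the purchasable activated form of 2-methylbut-3-yn-2-ol; the only sp3 ring carbon created on the way (in the transient dienone of the key step) is racemic and disappears on tautomerisation.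

Step 1
Reactants: 1 methyl 2,4,6-trihydroxybenzoate
Product: 2 methyl 4-(benzyloxy)-2,6-dihydroxybenzoate
Conditions: BnBr (1.0 equiv), K2CO3 (1.0 equiv), acetone, rt
Reagents that add atoms: benzyl bromide, BrCc1ccccc1
Why: Williamson etherification, in which the 4-hydroxyl, the most acidic one and the only one not hydrogen-bonded to the ester carbonyl, should be alkylated selectively while the two equivalent salicylate hydroxyls stay free.

Step 2
Reactants: 3 4-fluoro-2-hydroxybenzaldehyde
Product: 4 4-fluoro-2-(methoxymethoxy)benzaldehyde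
Conditions: MOMCl, iPr2NEt, CH2Cl2, 0 °C to rt
Reagents that add atoms: chloromethyl methyl ether, COCCl
Why: Standard O-alkylation of a phenol to its methoxymethyl (MOM) acetal, which masks the future hydroxyl on position 3 of ring B and is stable to base, peracid, hydrogenolysis and heat.

Step 3
Reactants: 2 methyl 4-(benzyloxy)-2,6-dihydroxybenzoate; 4 4-fluoro-2-(methoxymethoxy)benzaldehyde
Product: 5 methyl 4-(benzyloxy)-2-[4-formyl-3-(methoxymethoxy)phenoxy]-6-hydroxybenzoate
Conditions: K2CO3, DMSO, 90 °C (2 in twofold excess)
Reagents that add atoms: none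
Why: Nucleophilic aromatic substitution (SNAr) in which the para-formyl group activates the fluoride toward the phenoxide of 2, the two hydroxyls of 2 being equivalent so that mono-arylation gives a single constitution and the excess of 2 keeping double arylation low; this forms the diaryl ether between position 6 of ring A and position 1 of ring B.

Step 4
Reactants: 5 methyl 4-(benzyloxy)-2-[4-formyl-3-(methoxymethoxy)phenoxy]-6-hydroxybenzoate
Product: 7 methyl 4-(benzyloxy)-2-hydroxy-6-[4-hydroxy-3-(methoxymethoxy)phenoxy]benzoate, via aryl formate 6 (not isolated)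
Conditions: mCPBA, CH2Cl2, 0 °C to rt; then K2CO3 (cat.), MeOH, rt
Reagents that add atoms: 3-chloroperoxybenzoic acid, O=C(OO)c1cccc(Cl)c1
Why: Baeyer–Villiger (Dakin-type) oxidation in which the electron-rich 2,4-dioxygenated aryl group migrates to give formate 6, whose methanolysis frees the phenol on position 4 of ring B at a stage where no alkene is yet present.

Step 5
Reactants: 7 methyl 4-(benzyloxy)-2-hydroxy-6-[4-hydroxy-3-(methoxymethoxy)phenoxy]benzoate
Product: 8 methyl 2,4-dihydroxy-6-[4-hydroxy-3-(methoxymethoxy)phenoxy]benzoate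
Conditions: H2 (1 atm), 10% Pd/C, EtOAc, rt
Reagents that add atoms: none
Why: Catalytic hydrogenolysis of the benzyl ether, placed before any alkene or alkyne is introduced, with the MOM acetal, the ester and the diaryl ether inert.

Step 6
Reactants: 8 methyl 2,4-dihydroxy-6-[4-hydroxy-3-(methoxymethoxy)phenoxy]benzoate; 9 3-chloro-3-methylbut-1-yne
Product: 10 methyl 2-hydroxy-6-{3-(methoxymethoxy)-4-[(2-methylbut-3-yn-2-yl)oxy]phenoxy}-4-[(2-methylbut-3-yn-2-yl)oxy]benzoate
Conditions: 9 (2.5 equiv), CuCl2·2H2O (1 mol %), DBU, MeCN, 0 °C to rt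
Reagents that add atoms: none
Why: Copper-catalysed propargylic etherification (copper allenylidene intermediate) of the two free phenols on position 4 of ring A and position 4 of ring B, the hydroxyl on position 2 of ring A being held in a hydrogen bond to the ester and expected to stay unalkylated.

Step 7
Reactants: 11 2-methylbut-3-en-2-ol
Product: 12 tert-butyl 2-methylbut-3-en-2-yl carbonate
Conditions: n-BuLi, THF, −78 °C; Boc2O, to rt
Reagents that add atoms: di-tert-butyl dicarbonate, CC(C)(C)OC(=O)OC(=O)OC(C)(C)C
Why: Acylation of the lithium alkoxide of the tertiary allylic alcohol gives the mixed carbonate that serves as 1,1-dimethylallyl donor.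

Step 8
Reactants: 10 methyl 2-hydroxy-6-{3-(methoxymethoxy)-4-[(2-methylbut-3-yn-2-yl)oxy]phenoxy}-4-[(2-methylbut-3-yn-2-yl)oxy]benzoate; 12 tert-butyl 2-methylbut-3-en-2-yl carbonate
Product: 13 methyl 2-[(2-methylbut-3-en-2-yl)oxy]-6-{3-(methoxymethoxy)-4-[(2-methylbut-3-yn-2-yl)oxy]phenoxy}-4-[(2-methylbut-3-yn-2-yl)oxy]benzoate
Conditions: Pd(PPh3)4 (5 mol %), THF, 0 °C
Reagents that add atoms: none
Why: Tsuji–Trost decarboxylative O-allylation in which zerovalent palladium ionises 12, the released tert-butoxide deprotonates the only free phenol (position 2 of ring A), and the phenoxide attacks the more substituted terminus of the 1,1-dimethylallyl palladium cation under kinetic control to give the tertiary ether.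

Step 9
Reactants: 13 methyl 2-[(2-methylbut-3-en-2-yl)oxy]-6-{3-(methoxymethoxy)-4-[(2-methylbut-3-yn-2-yl)oxy]phenoxy}-4-[(2-methylbut-3-yn-2-yl)oxy]benzoate
Product: 15 methyl 7-hydroxy-5-{[8-(methoxymethoxy)-2,2-dimethyl-2H-chromen-6-yl]oxy}-2,2-dimethyl-8-(3-methylbut-2-en-1-yl)-2H-chromene-6-carboxylate, via prenylated phenol 14 (not isolated)
Conditions: PhNEt2, 100 °C, then 185 °C
Reagents that add atoms: none
Why: Aromatic Claisen rearrangement of the tertiary allyl ether at 100 °C should deliver the prenyl group to position 3 of ring A, the only free ortho position of that ether oxygen, and at 185 °C the two aryl propargyl ethers should undergo propargyl Claisen rearrangement, 1,5-hydrogen shift and oxa-6π electrocyclisation to the 2H-chromenes, the ring A ether being forced to position 5 of ring A because position 3 is now substituted and the ring B ether to position 5 of ring B because position 3 of that ring bears oxygen.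

Step 10
Reactants: 15 methyl 7-hydroxy-5-{[8-(methoxymethoxy)-2,2-dimethyl-2H-chromen-6-yl]oxy}-2,2-dimethyl-8-(3-methylbut-2-en-1-yl)-2H-chromene-6-carboxylate
Product: 16 7-hydroxy-5-{[8-(methoxymethoxy)-2,2-dimethyl-2H-chromen-6-yl]oxy}-2,2-dimethyl-8-(3-methylbut-2-en-1-yl)-2H-chromene-6-carboxylic acid
Conditions: KOH, EtOH/H2O, 80 °C; then 1 M HCl to pH 3, 0 °C
Reagents that add atoms: potassium hydroxide, [K+].[OH-]
Why: Saponification of the hindered salicylate ester with hot aqueous-ethanolic KOH, a standard hydrolysis for 2-hydroxy-3-prenylbenzoates, in which the phenoxide carboxylate dianion should resist carbon protonation and the cold acidification should avoid acid-promoted decarboxylation.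

Step 11
Reactants: 16 7-hydroxy-5-{[8-(methoxymethoxy)-2,2-dimethyl-2H-chromen-6-yl]oxy}-2,2-dimethyl-8-(3-methylbut-2-en-1-yl)-2H-chromene-6-carboxylic acid
Product: 18 7-[(tert-butyldimethylsilyl)oxy]-5-{[8-(methoxymethoxy)-2,2-dimethyl-2H-chromen-6-yl]oxy}-2,2-dimethyl-8-(3-methylbut-2-en-1-yl)-2H-chromene-6-carboxylic acid, via silyl ester 17 (not isolated)
Conditions: TBSCl, imidazole, DMAP (cat.), DMF, 40 °C; then AcOH/THF/H2O, rt
Reagents that add atoms: tert-butyldimethylsilyl chloride, CC(C)(C)[Si](C)(C)Cl
Why: Silylation of both the acid and the hindered phenol on position 2 of ring A, then selective hydrolysis of the far more labile silyl ester with aqueous acetic acid, should leave the aryl silyl ether and the MOM acetal in place.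

Step 12
Reactants: 18 7-[(tert-butyldimethylsilyl)oxy]-5-{[8-(methoxymethoxy)-2,2-dimethyl-2H-chromen-6-yl]oxy}-2,2-dimethyl-8-(3-methylbut-2-en-1-yl)-2H-chromene-6-carboxylic acid
Product: 19 7-[(tert-butyldimethylsilyl)oxy]-5-[(8-hydroxy-2,2-dimethyl-2H-chromen-6-yl)oxy]-2,2-dimethyl-8-(3-methylbut-2-en-1-yl)-2H-chromene-6-carboxylic acid
Conditions: TMSOTf (excess), 2,2′-bipyridyl, MeCN, 0 °C to rt; then H2O
Reagents that add atoms: none
Why: Cleavage of the aromatic MOM ether with a silyl triflate buffered by 2,2′-bipyridyl proceeds through the aryl trimethylsilyl ether under non-acidic conditions, so the acid-sensitive chromenes, the prenyl group and the hindered tert-butyldimethylsilyl ether should survive, and the aqueous work-up hydrolyses the trimethylsilyl ether and ester.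

Step 13
Reactants: 19 7-[(tert-butyldimethylsilyl)oxy]-5-[(8-hydroxy-2,2-dimethyl-2H-chromen-6-yl)oxy]-2,2-dimethyl-8-(3-methylbut-2-en-1-yl)-2H-chromene-6-carboxylic acid
Product: 21 garcinisidone D ring A tert-butyldimethylsilyl ether, via cyclohexadienone lactone 20 (not isolated)
Conditions: PhI(OAc)2 (1.05 equiv), (CF3)2CHOH/CH2Cl2, −20 to 0 °C
Reagents that add atoms: none
Why: Proposed new method: ligand exchange of the ring B phenol (position 3) at trivalent iodine and loss of iodobenzene should give a phenoxenium-type cation with charge on positions 2, 4 and 6 of ring B, and the carboxylate on position 1 of ring A, held over ring B by the diaryl ether oxygen, adds to position 6 of ring B to form the lactone C–O bond, after which the 4-acyloxycyclohexa-2,5-dienone 20, which bears hydrogen on that carbon, tautomerises to phenol 21. The closest known reaction types are the dearomative spirolactonisation of phenols carrying a carboxylic acid side chain and the para-acyloxylation of phenols with PhI(OAc)2, whereas a seven-membered closure at a para C–H position of a diaryl ether has no direct precedent. The one ring formed, the seven-membered lactone, closes in a 7-exo-trig mode by addition of the carboxylate oxygen to the ring B carbon para to the oxidised oxygen, the double bond from that carbon to position 5 lying outside the new ring. No stereocentre remains in the product, the sp3 carbon of 20 being transient and racemic. The step needs attack at position 6 of ring B (para to the oxidised oxygen) and not at position 2 (ortho, same tether length) or position 4, which should be secured by the intrinsically higher electrophilicity of the para position of phenoxenium ions, by the crowding of position 2 between two oxygen-bearing carbons, and by the non-nucleophilic fluoroalcohol, which leaves the tethered carboxylate as the only competent nucleophile. Oxidation should stay on ring B because the oxygen on position 2 of ring A is silylated and ring A carries the carboxyl group, and one equivalent of oxidant at low temperature limits further oxidation of the less electron-rich product to the quinone.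

Step 14
Reactants: 21 garcinisidone D ring A tert-butyldimethylsilyl ether
Product: 22 garcinisidone D
Conditions: Bu4NF, AcOH, THF, 0 °C
Reagents that add atoms: none
Why: Fluoride-mediated cleavage of the aryl silyl ether, buffered with acetic acid so that the phenoxide formed does not open the depsidone lactone.

Compound list
1 | methyl 2,4,6-trihydroxybenzoate | COC(=O)c1c(O)cc(O)cc1O | starting material
2 | methyl 4-(benzyloxy)-2,6-dihydroxybenzoate | COC(=O)c1c(O)cc(OCc2ccccc2)cc1O | intermediate
3 | 4-fluoro-2-hydroxybenzaldehyde | O=Cc1ccc(F)cc1O | starting material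
4 | 4-fluoro-2-(methoxymethoxy)benzaldehyde | COCOc1cc(F)ccc1C=O | intermediate
5 | methyl 4-(benzyloxy)-2-[4-formyl-3-(methoxymethoxy)phenoxy]-6-hydroxybenzoate | COC(=O)c1c(O)cc(OCc2ccccc2)cc1Oc1ccc(C=O)c(OCOC)c1 | intermediate
6 | methyl 4-(benzyloxy)-2-[4-(formyloxy)-3-(methoxymethoxy)phenoxy]-6-hydroxybenzoate | COC(=O)c1c(O)cc(OCc2ccccc2)cc1Oc1ccc(OC=O)c(OCOC)c1 | intermediate
7 | methyl 4-(benzyloxy)-2-hydroxy-6-[4-hydroxy-3-(methoxymethoxy)phenoxy]benzoate | COC(=O)c1c(O)cc(OCc2ccccc2)cc1Oc1ccc(O)c(OCOC)c1 | intermediate
8 | methyl 2,4-dihydroxy-6-[4-hydroxy-3-(methoxymethoxy)phenoxy]benzoate | COC(=O)c1c(O)cc(O)cc1Oc1ccc(O)c(OCOC)c1 | intermediate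
9 | 3-chloro-3-methylbut-1-yne | CC(C)(Cl)C#C | starting material
10 | methyl 2-hydroxy-6-{3-(methoxymethoxy)-4-[(2-methylbut-3-yn-2-yl)oxy]phenoxy}-4-[(2-methylbut-3-yn-2-yl)oxy]benzoate | COC(=O)c1c(O)cc(OC(C)(C)C#C)cc1Oc1ccc(OC(C)(C)C#C)c(OCOC)c1 | intermediate
11 | 2-methylbut-3-en-2-ol | CC(C)(O)C=C | starting material
12 | tert-butyl 2-methylbut-3-en-2-yl carbonate | CC(C)(C)OC(=O)OC(C)(C)C=C | intermediate
13 | methyl 2-[(2-methylbut-3-en-2-yl)oxy]-6-{3-(methoxymethoxy)-4-[(2-methylbut-3-yn-2-yl)oxy]phenoxy}-4-[(2-methylbut-3-yn-2-yl)oxy]benzoate | COC(=O)c1c(OC(C)(C)C=C)cc(OC(C)(C)C#C)cc1Oc1ccc(OC(C)(C)C#C)c(OCOC)c1 | intermediate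
14 | methyl 2-hydroxy-3-(3-methylbut-2-en-1-yl)-6-{3-(methoxymethoxy)-4-[(2-methylbut-3-yn-2-yl)oxy]phenoxy}-4-[(2-methylbut-3-yn-2-yl)oxy]benzoate | COC(=O)c1c(O)c(CC=C(C)C)c(OC(C)(C)C#C)cc1Oc1ccc(OC(C)(C)C#C)c(OCOC)c1 | intermediate
15 | methyl 7-hydroxy-5-{[8-(methoxymethoxy)-2,2-dimethyl-2H-chromen-6-yl]oxy}-2,2-dimethyl-8-(3-methylbut-2-en-1-yl)-2H-chromene-6-carboxylate | COC(=O)c1c(O)c(CC=C(C)C)c2OC(C)(C)C=Cc2c1Oc1cc(OCOC)c2OC(C)(C)C=Cc2c1 | intermediate
16 | 7-hydroxy-5-{[8-(methoxymethoxy)-2,2-dimethyl-2H-chromen-6-yl]oxy}-2,2-dimethyl-8-(3-methylbut-2-en-1-yl)-2H-chromene-6-carboxylic acid | OC(=O)c1c(O)c(CC=C(C)C)c2OC(C)(C)C=Cc2c1Oc1cc(OCOC)c2OC(C)(C)C=Cc2c1 | intermediate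
17 | tert-butyldimethylsilyl 7-[(tert-butyldimethylsilyl)oxy]-5-{[8-(methoxymethoxy)-2,2-dimethyl-2H-chromen-6-yl]oxy}-2,2-dimethyl-8-(3-methylbut-2-en-1-yl)-2H-chromene-6-carboxylate | CC(C)(C)[Si](C)(C)OC(=O)c1c(O[Si](C)(C)C(C)(C)C)c(CC=C(C)C)c2OC(C)(C)C=Cc2c1Oc1cc(OCOC)c2OC(C)(C)C=Cc2c1 | intermediate
18 | 7-[(tert-butyldimethylsilyl)oxy]-5-{[8-(methoxymethoxy)-2,2-dimethyl-2H-chromen-6-yl]oxy}-2,2-dimethyl-8-(3-methylbut-2-en-1-yl)-2H-chromene-6-carboxylic acid | OC(=O)c1c(O[Si](C)(C)C(C)(C)C)c(CC=C(C)C)c2OC(C)(C)C=Cc2c1Oc1cc(OCOC)c2OC(C)(C)C=Cc2c1 | intermediate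
19 | 7-[(tert-butyldimethylsilyl)oxy]-5-[(8-hydroxy-2,2-dimethyl-2H-chromen-6-yl)oxy]-2,2-dimethyl-8-(3-methylbut-2-en-1-yl)-2H-chromene-6-carboxylic acid | OC(=O)c1c(O[Si](C)(C)C(C)(C)C)c(CC=C(C)C)c2OC(C)(C)C=Cc2c1Oc1cc(O)c2OC(C)(C)C=Cc2c1 | intermediate
20 | cyclohexadienone lactone (racemic; seven-membered lactone closed, ring B a 4-acyloxycyclohexa-2,5-dienone with the ketone on position 3 and with hydrogen and the ester oxygen on position 6) | CC(C)=CCc1c(O[Si](C)(C)C(C)(C)C)c2c(c3c1OC(C)(C)C=C3)OC1=CC(=O)C3=C(C=CC(C)(C)O3)C1OC2=O | intermediate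
21 | garcinisidone D ring A tert-butyldimethylsilyl ether | CC(C)=CCc1c(O[Si](C)(C)C(C)(C)C)c2c(c3c1OC(C)(C)C=C3)Oc1cc(O)c3c(c1OC2=O)C=CC(C)(C)O3 | intermediate
22 | garcinisidone D | CC(C)=CCc1c(O)c2c(c3c1OC(C)(C)C=C3)Oc1cc(O)c3c(c1OC2=O)C=CC(C)(C)O3 | target

Total step count: 14. Longest linear sequence: 12 steps (steps 1, 3, 4, 5, 6, 8, 9, 10, 11, 12, 13, 14 from compound 1).

Steps most likely to fail

Step 13 (the new method). What may go wrong: the carboxylate adds at position 2 of ring B instead of position 6, the cation is intercepted at the alkoxy-bearing position 4, the product phenol is oxidised on to the quinone, or the oxidant attacks the chromene double bonds. The fallback uses known chemistry, sets out from 19 and comes back at 21. Teuber oxidation of the ring B phenol with (KSO3)2NO in phosphate-buffered aqueous acetone should give the para-quinone acid 7-[(tert-butyldimethylsilyl)oxy]-5-[(2,2-dimethyl-5,8-dioxo-5,8-dihydro-2H-chromen-6-yl)oxy]-2,2-dimethyl-8-(3-methylbut-2-en-1-yl)-2H-chromene-6-carboxylic acid F1. Reduction with Na2S2O4 should give the hydroquinone acid 7-[(tert-butyldimethylsilyl)oxy]-5-[(5,8-dihydroxy-2,2-dimethyl-2H-chromen-6-yl)oxy]-2,2-dimethyl-8-(3-methylbut-2-en-1-yl)-2H-chromene-6-carboxylic acid F2. Carbodiimide lactonisation of F2 (DCC, CH2Cl2, high dilution), in which only the new hydroxyl on position 6 of ring B can close a seven-membered ring, then gives 21. Here the oxygen on position 6 of ring B is installed first and the ring is closed by acyl substitution instead of oxidative C–O bond formation.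

Step 8. What may go wrong: slow O-allylation of the hydrogen-bonded phenol on position 2 of ring A, re-ionisation of the tertiary ether by zerovalent palladium with drift to the linear O-prenyl ether, or interference of the terminal alkynes with the catalyst. The fallback sets out from 10 and comes back at 14. Direct ortho C-prenylation of the sodium phenoxide of 10 in a non-polar solvent (NaH, toluene, then 1-bromo-3-methylbut-2-ene, 60 °C), a C-alkylation of the tight ion pair at the free ortho carbon (position 3 of ring A), should give 14 without passing through an allyl ether. Compound 14 is then heated at 185 °C as in the second stage of step 9. This detour makes no compound outside the list (F0).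

Step 9. What may go wrong: the ring A propargyl ether rearranges before the allyl group has migrated and so reaches position 3 of ring A, the allenyl dienone formed by attack on the prenyl-bearing position 3 is diverted into an intramolecular Diels–Alder reaction instead of reverting, or material degrades at 185 °C. The fallback sets out from 13 and comes back at 15. Only the first stage (100 °C) is run and 14 is isolated. Both pyran rings are then closed at room temperature by 6-endo hydroarylation of the aryl propargyl ethers under catalysis by the monovalent gold complex Ph3PAuNTf2 in CH2Cl2. This replaces the thermal pericyclic sequence by π-acid catalysis and should give 15. This detour makes no compound outside the list (F0).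

Further compounds
F1 | step 13 | 7-[(tert-butyldimethylsilyl)oxy]-5-[(2,2-dimethyl-5,8-dioxo-5,8-dihydro-2H-chromen-6-yl)oxy]-2,2-dimethyl-8-(3-methylbut-2-en-1-yl)-2H-chromene-6-carboxylic acid | OC(=O)c1c(O[Si](C)(C)C(C)(C)C)c(CC=C(C)C)c2OC(C)(C)C=Cc2c1OC1=CC(=O)C2=C(C=CC(C)(C)O2)C1=O
F2 | step 13 | 7-[(tert-butyldimethylsilyl)oxy]-5-[(5,8-dihydroxy-2,2-dimethyl-2H-chromen-6-yl)oxy]-2,2-dimethyl-8-(3-methylbut-2-en-1-yl)-2H-chromene-6-carboxylic acid | OC(=O)c1c(O[Si](C)(C)C(C)(C)C)c(CC=C(C)C)c2OC(C)(C)C=Cc2c1Oc1cc(O)c2OC(C)(C)C=Cc2c1O
F0 | step 8 | none | none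
F0 | step 9 | none | none
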